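**Retrosynthetic overview**
- C1–C14 is the last bond: a 2‑(methoxycarbonyl)allylindium (the acrylate β‑carbon made nucleophilic, an ester homoenolate equivalent) adds intramolecularly to an unprotected α‑hydroxy aldehyde. This closes the 14‑membered carbocycle and sets C1 and C14; γ‑lactonisation follows in the same pot.
- The seco precursor comes from an acyclic triol: cross‑metathesis installs the (Z)‑2‑(bromomethyl)enoate, and selective oxidation of the primary alcohol reveals the C14 aldehyde.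
- C7–C8 is made by a ligand‑controlled Nozaki–Hiyama–Kishi union of a C8–C14 alkenyl bromide with a C1–C7 epoxy aldehyde.
- The C8–C14 piece comes from Brown (Z)‑crotylboration (C12, C13) and hydrozirconation/allylation; the C1–C7 piece from Negishi carboalumination/allylation and Shi epoxidation (C3, C4).
- Ring order: oxirane, then 14‑membered carbocycle, then γ‑lactone.

Assumption: cembrane numbering is used (C1 = ring CH bearing C15; C3/C4 = oxirane; C7, C13 = carbinols; C8=C19 and C15=C17 = methylidenes; C14 = lactone O–CH; C16 = lactone C=O); the given SMILES is (1S,3R,4R,7R,12S,13R,14R).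

**Step 1**
Reactants: 1 (tert-butyldimethylsilyloxy)acetaldehyde; 2 cis-but-2-ene
Product: 5 (2R,3S)-1-(tert-butyldimethylsilyloxy)-3-methylpent-4-en-2-ol, via (Z)-crotylpotassium 3 (not isolated), via (Z)-crotyldiisopinocampheylborane 4 (not isolated)
Conditions: 2, KOt-Bu, n-BuLi, THF, −78 to −45 °C; (+)-Ipc2BOMe, −78 °C; BF3·OEt2; 1, −78 °C; then NaOH, H2O2, rt
Reagents that add atoms: none
Why: Brown asymmetric crotylboration through a closed chair transition state, in which the Z‑crotyl geometry gives the 12,13‑syn relationship and the isopinocampheyl groups derived from (−)-α-pinene direct attack to the Re face of 1, setting C13 (R) and C12 (S).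

**Step 2**
Reactants: 5 (2R,3S)-1-(tert-butyldimethylsilyloxy)-3-methylpent-4-en-2-ol; 6 2,3-dibromopropene
Product: 8 (2R,3S)-7-bromo-1-(tert-butyldimethylsilyloxy)-3-methyloct-7-en-2-ol, via alkylzirconocene chloride 7 (not isolated)
Conditions: Cp2Zr(H)Cl (2.2 equiv), THF, rt; then CuBr·SMe2 (10 mol%), 6, 0 °C to rt
Reagents that add atoms: none
Why: Schwartz hydrozirconation puts zirconium on the terminal carbon (the hydroxyl rides as its zirconium alkoxide), and copper‑catalysed allylic substitution on 6 gives the 2‑bromo‑1‑alkene whether it goes SN2 or SN2′; no stereocentre is touched.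

**Step 3**
Reactants: 9 pent-4-yn-1-ol; 10 allyl bromide
Product: 12 (E)-4-methylocta-4,7-dien-1-ol, via (E)-alkenyldimethylalane 11 (not isolated)
Conditions: Me3Al (3 equiv), Cp2ZrCl2 (25 mol%), CH2Cl2, 0 °C to rt; then 10, Pd(PPh3)4 (3 mol%), THF, rt
Reagents that add atoms: trimethylaluminium, C[Al](C)C
Why: Negishi zirconium‑catalysed carboalumination adds Me–Al syn across the alkyne with methyl on the internal carbon, and the alkenylalane couples with allyl bromide under zerovalent palladium catalysis with retention, fixing the E trisubstituted C3=C4 olefin.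

**Step 4**
Reactants: 12 (E)-4-methylocta-4,7-dien-1-ol
Product: 13 3-[(2R,3R)-2-methyl-3-(prop-2-enyl)oxiran-2-yl]propan-1-ol
Conditions: Shi ketone (D-fructose-derived, 30 mol%), KHSO5 (Oxone), K2CO3, Bu4NHSO4, MeCN/dimethoxymethane/aq. Na2B4O7, 0 °C
Reagents that add atoms: potassium peroxymonosulfate KHSO5, [K+].[O-]S(=O)(=O)OO
Why: Shi asymmetric epoxidation, in which the chiral dioxirane attacks the electron‑rich E‑trisubstituted olefin through the spiro transition state (the terminal vinyl is much slower) and gives the (R,R)-oxirane, setting C3 (R) and C4 (R) under basic conditions that keep the epoxy alcohol from cyclising.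

**Step 5**
Reactants: 13 3-[(2R,3R)-2-methyl-3-(prop-2-enyl)oxiran-2-yl]propan-1-ol
Product: 14 3-[(2R,3R)-2-methyl-3-(prop-2-enyl)oxiran-2-yl]propanal
Conditions: [Cu(MeCN)4]OTf (5 mol%), 2,2′-bipyridine, TEMPO, N-methylimidazole, air, MeCN, rt
Reagents that add atoms: none
Why: Stahl aerobic copper/TEMPO oxidation converts the primary alcohol to the aldehyde under mildly basic, non‑acidic conditions that leave the trisubstituted epoxide and the vinyl group untouched.

**Step 6**
Reactants: 8 (2R,3S)-7-bromo-1-(tert-butyldimethylsilyloxy)-3-methyloct-7-en-2-ol; 14 3-[(2R,3R)-2-methyl-3-(prop-2-enyl)oxiran-2-yl]propanal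
Product: 16 (2R,3S,8R)-1-(tert-butyldimethylsilyloxy)-3-methyl-7-methylidene-10-[(2R,3R)-2-methyl-3-(prop-2-enyl)oxiran-2-yl]decane-2,8-diol, via alkenylchromium dichloride 15 (not isolated)
Conditions: CrCl2 (4 equiv), NiCl2 (5 mol%), valinol-derived oxazoline–sulfonamide ligand (Kishi type, 4.4 equiv), Et3N, THF, rt
Reagents that add atoms: none
Why: Asymmetric Nozaki–Hiyama–Kishi coupling, in which the nickel‑catalysed alkenylchromium adds only to the aldehyde (free OH, silyl ether and epoxide tolerated) and the chiral sulfonamide on chromium directs Si‑face addition to give C7 (R); the ligand enantiomer is the one that gives this sense, confirmed by Mosher analysis of 16.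

**Step 7**
Reactants: 16 (2R,3S,8R)-1-(tert-butyldimethylsilyloxy)-3-methyl-7-methylidene-10-[(2R,3R)-2-methyl-3-(prop-2-enyl)oxiran-2-yl]decane-2,8-diol
Product: 17 (2R,3S,8R)-3-methyl-7-methylidene-10-[(2R,3R)-2-methyl-3-(prop-2-enyl)oxiran-2-yl]decane-1,2,8-triol
Conditions: Bu4NF, THF, 0 °C to rt
Reagents that add atoms: none
Why: Fluoride cleavage of the primary silyl ether under mildly basic conditions that the epoxy alcohol survives.

**Step 8**
Reactants: 17 (2R,3S,8R)-3-methyl-7-methylidene-10-[(2R,3R)-2-methyl-3-(prop-2-enyl)oxiran-2-yl]decane-1,2,8-triol; 18 methyl 2-(bromomethyl)acrylate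
Product: 19 methyl (2Z)-2-(bromomethyl)-4-{(2R,3R)-3-methyl-3-[(3R,8S,9R)-3,9,10-trihydroxy-8-methyl-4-methylidenedecyl]oxiran-2-yl}but-2-enoate
Conditions: RuCl2(H2IMes)(=CH-C6H4-2-O-i-Pr) (Hoveyda–Grubbs second-generation catalyst, 10 mol%), 18 (5 equiv), 1,4-benzoquinone (20 mol%), CH2Cl2, 40 °C
Reagents that add atoms: none
Why: Olefin cross‑metathesis of the only monosubstituted alkene with a 1,1‑disubstituted acrylate (as with methacrylates) gives the trisubstituted enoate with the chain trans to the ester, which is the Z isomer here; the 1,1‑disubstituted C8 olefin and free hydroxyls do not interfere.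

**Step 9**
Reactants: 19 methyl (2Z)-2-(bromomethyl)-4-{(2R,3R)-3-methyl-3-[(3R,8S,9R)-3,9,10-trihydroxy-8-methyl-4-methylidenedecyl]oxiran-2-yl}but-2-enoate
Product: 20 methyl (2Z)-2-(bromomethyl)-4-{(2R,3R)-3-[(3R,8S,9R)-3,9-dihydroxy-8-methyl-4-methylidene-10-oxodecyl]-3-methyloxiran-2-yl}but-2-enoate
Conditions: TEMPO (10 mol%), N-chlorosuccinimide (1.2 equiv), Bu4NCl (10 mol%), CH2Cl2/aq. NaHCO3–K2CO3 (pH 8.6), 0 °C; used crude
Reagents that add atoms: none
Why: Oxoammonium (TEMPO/N‑chlorosuccinimide) oxidation is sterically selective for the primary hydroxyl over the two secondary ones, and the buffered medium protects the epoxide and the C13 stereocentre.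

**Step 10**
Reactants: 20 methyl (2Z)-2-(bromomethyl)-4-{(2R,3R)-3-[(3R,8S,9R)-3,9-dihydroxy-8-methyl-4-methylidene-10-oxodecyl]-3-methyloxiran-2-yl}but-2-enoate
Product: 23 (1S,3R,4R,7R,12S,13R,14R)-3,4-epoxy-7,13-dihydroxycembra-8(19),15(17)-dien-16,14-olide, via allylindium dibromide 21 (not isolated), via seco hydroxy ester 22 (not isolated)
Conditions: indium powder (3 equiv), THF/H2O (1:1), slow addition of 20 to 2 mM, rt; then extraction and 2-hydroxypyridine (20 mol%), PhMe, 60 °C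
Reagents that add atoms: none
Why: Proposed new method: indium inserts into the allylic C–Br bond to give allylindium 21, in which the acrylate β‑carbon C1 (an acceptor position in 20) is now the γ‑nucleophile of an ester homoenolate equivalent and adds intramolecularly to the aldehyde carbon C14 (two natively electrophilic carbons) through a Barbier‑type chair transition state, where chelation of indium by the free C13 hydroxyl gives 13,14‑syn and the Z geometry gives 1,14‑syn (C1 S, C14 R), after which hydroxy ester 22 closes to the cis γ‑lactone; the closest known reactions are the intermolecular indium‑promoted coupling of (Z)-2-(bromomethyl)-2-alkenoates with unprotected α‑hydroxy aldehydes in water (syn,syn‑selective) and the CrCl2‑mediated allylic bromide–aldehyde closure of 14‑membered epoxy cembranoid rings.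

**Compound list**
1 | (tert-butyldimethylsilyloxy)acetaldehyde | O=CCO[Si](C)(C)C(C)(C)C | starting material
2 | cis-but-2-ene | C/C=C\C | starting material
3 | (Z)-crotylpotassium | C/C=C\C[K] | intermediate
4 | (Z)-crotyldiisopinocampheylborane (Ipc from (−)-α-pinene) | C/C=C\CB([C@H]1C[C@H]2C[C@@H]([C@@H]1C)C2(C)C)[C@H]1C[C@H]2C[C@@H]([C@@H]1C)C2(C)C | intermediate
5 | (2R,3S)-1-(tert-butyldimethylsilyloxy)-3-methylpent-4-en-2-ol | C=C[C@H](C)[C@@H](O)CO[Si](C)(C)C(C)(C)C | intermediate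
6 | 2,3-dibromopropene | C=C(Br)CBr | starting material
7 | alkylzirconocene chloride from 5 (C-terminal Zr, O-zirconated) | Cl[Zr](C1C=CC=C1)(C1C=CC=C1)CC[C@H](C)[C@@H](O[Zr](Cl)(C1C=CC=C1)C1C=CC=C1)CO[Si](C)(C)C(C)(C)C | intermediate
8 | (2R,3S)-7-bromo-1-(tert-butyldimethylsilyloxy)-3-methyloct-7-en-2-ol | C=C(Br)CCC[C@H](C)[C@@H](O)CO[Si](C)(C)C(C)(C)C | intermediate
9 | pent-4-yn-1-ol | C#CCCCO | starting material
10 | allyl bromide | C=CCBr | starting material
11 | (E)-alkenyldimethylalane from 9 (O-aluminated) | C[Al](C)/C=C(\C)CCCO[Al](C)C | intermediate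
12 | (E)-4-methylocta-4,7-dien-1-ol | C=CC/C=C(\C)CCCO | intermediate
13 | 3-[(2R,3R)-2-methyl-3-(prop-2-enyl)oxiran-2-yl]propan-1-ol | C=CC[C@H]1O[C@]1(C)CCCO | intermediate
14 | 3-[(2R,3R)-2-methyl-3-(prop-2-enyl)oxiran-2-yl]propanal | C=CC[C@H]1O[C@]1(C)CCC=O | intermediate
15 | alkenylchromium dichloride from 8 | C=C([Cr](Cl)Cl)CCC[C@H](C)[C@@H](O)CO[Si](C)(C)C(C)(C)C | intermediate
16 | (2R,3S,8R)-1-(tert-butyldimethylsilyloxy)-3-methyl-7-methylidene-10-[(2R,3R)-2-methyl-3-(prop-2-enyl)oxiran-2-yl]decane-2,8-diol | C=CC[C@H]1O[C@]1(C)CC[C@@H](O)C(=C)CCC[C@H](C)[C@@H](O)CO[Si](C)(C)C(C)(C)C | intermediate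
17 | (2R,3S,8R)-3-methyl-7-methylidene-10-[(2R,3R)-2-methyl-3-(prop-2-enyl)oxiran-2-yl]decane-1,2,8-triol | C=CC[C@H]1O[C@]1(C)CC[C@@H](O)C(=C)CCC[C@H](C)[C@@H](O)CO | intermediate
18 | methyl 2-(bromomethyl)acrylate | C=C(CBr)C(=O)OC | starting material
19 | methyl (2Z)-2-(bromomethyl)-4-{(2R,3R)-3-methyl-3-[(3R,8S,9R)-3,9,10-trihydroxy-8-methyl-4-methylidenedecyl]oxiran-2-yl}but-2-enoate | COC(=O)/C(CBr)=C/C[C@H]1O[C@]1(C)CC[C@@H](O)C(=C)CCC[C@H](C)[C@@H](O)CO | intermediate
20 | methyl (2Z)-2-(bromomethyl)-4-{(2R,3R)-3-[(3R,8S,9R)-3,9-dihydroxy-8-methyl-4-methylidene-10-oxodecyl]-3-methyloxiran-2-yl}but-2-enoate | COC(=O)/C(CBr)=C/C[C@H]1O[C@]1(C)CC[C@@H](O)C(=C)CCC[C@H](C)[C@@H](O)C=O | intermediate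
21 | allylindium dibromide from 20 (In on C17) | COC(=O)/C(C[In](Br)Br)=C/C[C@H]1O[C@]1(C)CC[C@@H](O)C(=C)CCC[C@H](C)[C@@H](O)C=O | intermediate
22 | methyl (1S,3R,4R,7R,12S,13R,14R)-3,4-epoxy-7,13,14-trihydroxycembra-8(19),15(17)-dien-16-oate | C=C1CCC[C@H](C)[C@@H](O)[C@H](O)[C@H](C(=C)C(=O)OC)C[C@H]2O[C@]2(C)CC[C@H]1O | intermediate
23 | (1S,3R,4R,7R,12S,13R,14R)-3,4-epoxy-7,13-dihydroxycembra-8(19),15(17)-dien-16,14-olide | C=C1CCC[C@H](C)[C@@H](O)[C@@H]2OC(=O)C(=C)[C@@H]2C[C@H]2O[C@]2(C)CC[C@H]1O | target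

**Totals**
Total step count: 10. Longest linear sequence: 8 steps (9 → 12 → 13 → 14 → 16 → 17 → 19 → 20 → 23; steps 3–10).

**Three steps most likely to fail**

Step 10 (macrocyclic indium closure). The macrocyclic version is unprecedented: the allylindium may be protonated or oligomerise before it finds the aldehyde, and ring strain could erode the syn,syn control. The fallback sets out from 8 and 13 and comes back at 23, making the same C1–C14 bond intermolecularly and closing the ring at C7–C8 instead. Compound 8 is desilylated (Bu4NF) to (2R,3S)-7-bromo-3-methyloct-7-ene-1,2-diol F1 and oxidised (TEMPO/N-chlorosuccinimide) to (2R,3S)-7-bromo-2-hydroxy-3-methyloct-7-enal F2. Compound 13 is cross‑metathesised with 18 to methyl (2Z)-2-(bromomethyl)-4-[(2R,3R)-3-(3-hydroxypropyl)-3-methyloxiran-2-yl]but-2-enoate F3. F2 and F3 are joined with indium in THF/H2O and lactonised to (4S,5R)-5-[(1R,2S)-6-bromo-1-hydroxy-2-methylhept-6-enyl]-4-{[(2R,3R)-3-(3-hydroxypropyl)-3-methyloxiran-2-yl]methyl}-3-methylideneoxolan-2-one F4. Its primary alcohol is oxidised (TEMPO/N-chlorosuccinimide) to (4S,5R)-5-[(1R,2S)-6-bromo-1-hydroxy-2-methylhept-6-enyl]-3-methylidene-4-{[(2R,3R)-3-methyl-3-(3-oxopropyl)oxiran-2-yl]methyl}oxolan-2-one F5. An intramolecular Nozaki–Hiyama–Kishi reaction (CrCl2, NiCl2 cat., the sulfonamide ligand of step 6, high dilution) then closes the ring and gives 23.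

Step 8 (cross‑metathesis with the bromomethyl acrylate). The 1,1‑disubstituted, electron‑poor partner may react too slowly on this polyfunctional substrate, or the allylic bromide may degrade the catalyst. The fallback sets out from 17 and comes back at 23, replacing the allyl bromide by a simple enoate and the allylindium by a ketyl. Compound 17 is cross‑metathesised with methyl acrylate (same ruthenium catalyst) to methyl (2E)-4-{(2R,3R)-3-methyl-3-[(3R,8S,9R)-3,9,10-trihydroxy-8-methyl-4-methylidenedecyl]oxiran-2-yl}but-2-enoate F6. The primary alcohol is oxidised (TEMPO/N-chlorosuccinimide) to methyl (2E)-4-{(2R,3R)-3-[(3R,8S,9R)-3,9-dihydroxy-8-methyl-4-methylidene-10-oxodecyl]-3-methyloxiran-2-yl}but-2-enoate F7. SmI2 (THF/MeOH, −78 °C, high dilution) converts the aldehyde into its ketyl, which adds to the enoate β‑carbon; lactonisation gives (1S,3R,4R,7R,12S,13R,14R)-3,4-epoxy-7,13-dihydroxy-17-norcembr-8(19)-en-16,14-olide F8. Excess LDA then dimethylmethylideneammonium iodide gives (1S,3R,4R,7R,12S,13R,14R)-17-(dimethylamino)-3,4-epoxy-7,13-dihydroxycembr-8(19)-en-16,14-olide F9 (C15 epimers), and MeI followed by NaHCO3 eliminates trimethylamine to give 23.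

Step 6 (asymmetric coupling of a 2‑bromoalkene). The alkenyl bromide may be sluggish under NiCl2/CrCl2, and the facial control at C7 depends on a ligand whose sense must be confirmed. The fallback sets out from 8 and 14 and comes back at 16, using an organolithium addition followed by reagent‑controlled reduction. Compound 8 is treated with t-BuLi (3.2 equiv, Et2O, −78 °C) and the alkoxide–alkenyllithium is added to 14 to give (2R,3S,8RS)-1-(tert-butyldimethylsilyloxy)-3-methyl-7-methylidene-10-[(2R,3R)-2-methyl-3-(prop-2-enyl)oxiran-2-yl]decane-2,8-diol F10. MnO2 oxidises only the allylic alcohol, giving (8S,9R)-10-(tert-butyldimethylsilyloxy)-9-hydroxy-8-methyl-4-methylidene-1-[(2R,3R)-2-methyl-3-(prop-2-enyl)oxiran-2-yl]decan-3-one F11. Corey–Bakshi–Shibata reduction ((S)-2-methyl-CBS-oxazaborolidine, catecholborane, −78 °C) then gives 16 with 7R.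

**Further compounds**
F1 | step 10 | (2R,3S)-7-bromo-3-methyloct-7-ene-1,2-diol | C=C(Br)CCC[C@H](C)[C@@H](O)CO
F2 | step 10 | (2R,3S)-7-bromo-2-hydroxy-3-methyloct-7-enal | C=C(Br)CCC[C@H](C)[C@@H](O)C=O
F3 | step 10 | methyl (2Z)-2-(bromomethyl)-4-[(2R,3R)-3-(3-hydroxypropyl)-3-methyloxiran-2-yl]but-2-enoate | COC(=O)/C(CBr)=C/C[C@H]1O[C@]1(C)CCCO
F4 | step 10 | (4S,5R)-5-[(1R,2S)-6-bromo-1-hydroxy-2-methylhept-6-enyl]-4-{[(2R,3R)-3-(3-hydroxypropyl)-3-methyloxiran-2-yl]methyl}-3-methylideneoxolan-2-one | C=C(Br)CCC[C@H](C)[C@@H](O)[C@@H]1OC(=O)C(=C)[C@@H]1C[C@H]1O[C@]1(C)CCCO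
F5 | step 10 | (4S,5R)-5-[(1R,2S)-6-bromo-1-hydroxy-2-methylhept-6-enyl]-3-methylidene-4-{[(2R,3R)-3-methyl-3-(3-oxopropyl)oxiran-2-yl]methyl}oxolan-2-one | C=C(Br)CCC[C@H](C)[C@@H](O)[C@@H]1OC(=O)C(=C)[C@@H]1C[C@H]1O[C@]1(C)CCC=O
F6 | step 8 | methyl (2E)-4-{(2R,3R)-3-methyl-3-[(3R,8S,9R)-3,9,10-trihydroxy-8-methyl-4-methylidenedecyl]oxiran-2-yl}but-2-enoate | COC(=O)/C=C/C[C@H]1O[C@]1(C)CC[C@@H](O)C(=C)CCC[C@H](C)[C@@H](O)CO
F7 | step 8 | methyl (2E)-4-{(2R,3R)-3-[(3R,8S,9R)-3,9-dihydroxy-8-methyl-4-methylidene-10-oxodecyl]-3-methyloxiran-2-yl}but-2-enoate | COC(=O)/C=C/C[C@H]1O[C@]1(C)CC[C@@H](O)C(=C)CCC[C@H](C)[C@@H](O)C=O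
F8 | step 8 | (1S,3R,4R,7R,12S,13R,14R)-3,4-epoxy-7,13-dihydroxy-17-norcembr-8(19)-en-16,14-olide | C=C1CCC[C@H](C)[C@@H](O)[C@@H]2OC(=O)C[C@@H]2C[C@H]2O[C@]2(C)CC[C@H]1O
F9 | step 8 | (1S,3R,4R,7R,12S,13R,14R)-17-(dimethylamino)-3,4-epoxy-7,13-dihydroxycembr-8(19)-en-16,14-olide (C15 epimers) | C=C1CCC[C@H](C)[C@@H](O)[C@@H]2OC(=O)C(CN(C)C)[C@@H]2C[C@H]2O[C@]2(C)CC[C@H]1O
F10 | step 6 | (2R,3S,8RS)-1-(tert-butyldimethylsilyloxy)-3-methyl-7-methylidene-10-[(2R,3R)-2-methyl-3-(prop-2-enyl)oxiran-2-yl]decane-2,8-diol | C=CC[C@H]1O[C@]1(C)CCC(O)C(=C)CCC[C@H](C)[C@@H](O)CO[Si](C)(C)C(C)(C)C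
F11 | step 6 | (8S,9R)-10-(tert-butyldimethylsilyloxy)-9-hydroxy-8-methyl-4-methylidene-1-[(2R,3R)-2-methyl-3-(prop-2-enyl)oxiran-2-yl]decan-3-one | C=CC[C@H]1O[C@]1(C)CCC(=O)C(=C)CCC[C@H](C)[C@@H](O)CO[Si](C)(C)C(C)(C)C
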